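Ring A (C1 prenyl, C2 OH, C3 H, C4 OH, C5 CHO, C6 aroyl) is disconnected at C1–C6 and C2–C3. The route exploits the adjacent acyl carbons at C5/C6 and the 1,3-related oxygens at C2/C4 of ring A: C3–C6 are carried by a 4-MOM-oxy-2-pyrone bearing a C5 ester and the ring B aroyl group at C6, C1–C2 by a prenyl-substituted silyl ynol ether. One inverse-electron-demand [4+2] cycloaddition with loss of CO2 delivers the hexasubstituted benzene and leaves the crowded diaryl ketone intact, so no two hindered arenes are ever coupled. Ring B derives from orcinol; ester-to-aldehyde adjustment and deprotection finish the synthesis.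

Key step: step 8

Assumption: compounds 1, 4, 8 and 13 are taken as purchasable; the pyrone carbons C3–C6 keep the ring A numbers given above, and the target has no stereocentre and no stereogenic alkene, so no configuration has to be set.

Step 1
Reactants: 1 orcinol (5-methylbenzene-1,3-diol)
Product: 2 4-chloro-5-methylbenzene-1,3-diol
Conditions: SO2Cl2 (1.0 equiv), Et2O, 0 °C → rt
Reagents that add atoms: sulfuryl chloride, O=S(=O)(Cl)Cl
Why: Electrophilic aromatic chlorination should go mainly to C4, which is para to one hydroxyl and ortho to the other and less crowded than C2 between the two hydroxyls, the minor 2-chloro and dichloro products being removed by crystallisation.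

Step 2
Reactants: 2 4-chloro-5-methylbenzene-1,3-diol
Product: 3 2-chloro-1,5-bis(methoxymethoxy)-3-methylbenzene
Conditions: MOMCl, i-Pr2NEt, CH2Cl2, 0 °C → rt
Reagents that add atoms: chloromethyl methyl ether, COCCl
Why: Williamson-type O-alkylation of both phenols with the reactive α-chloro ether installs acetal ethers that direct the later lithiation and can be removed together under mild acid.

Step 3
Reactants: 3 2-chloro-1,5-bis(methoxymethoxy)-3-methylbenzene; 4 diethyl oxalate
Product: 6 ethyl 2-[3-chloro-2,6-bis(methoxymethoxy)-4-methylphenyl]-2-oxoacetate, via aryllithium 5 (not isolated)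
Conditions: n-BuLi, THF, 0 °C; then cannulated into 4 (3 equiv), THF, −78 °C; AcOH quench
Reagents that add atoms: none
Why: Directed ortho-metalation removes the proton between the two MOM ethers (the most acidic ring position through double coordination of lithium, and not ortho to chlorine, so no aryne can form), and inverse addition to excess oxalate stops the acyl substitution at the α-keto ester.

Step 4
Reactants: 6 ethyl 2-[3-chloro-2,6-bis(methoxymethoxy)-4-methylphenyl]-2-oxoacetate
Product: 7 2-[3-chloro-2,6-bis(methoxymethoxy)-4-methylphenyl]-2-oxoacetic acid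
Conditions: LiOH·H2O, THF/H2O, 0 °C; then 1 M HCl to pH 3–4, 0 °C
Reagents that add atoms: lithium hydroxide, [Li+].[OH-]
Why: Saponification of an α-keto ester is fast at 0 °C because the neighbouring ketone activates the ester, and brief cold acidification to pH 3–4 should liberate the acid without touching the MOM ethers.

Step 5
Reactants: 7 2-[3-chloro-2,6-bis(methoxymethoxy)-4-methylphenyl]-2-oxoacetic acid; 8 dimethyl 3-oxoglutarate (dimethyl 3-oxopentanedioate)
Product: 11 methyl 6-[3-chloro-2,6-bis(methoxymethoxy)-4-methylbenzoyl]-4-hydroxy-2-oxo-2H-pyran-5-carboxylate, via aryl glyoxylyl chloride 9 (not isolated), via C-acylated oxoglutarate 10 (not isolated)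
Conditions: 1-chloro-N,N,2-trimethylprop-1-en-1-amine, CH2Cl2, 0 °C → rt; then 8, MgCl2, pyridine, CH2Cl2, 0 °C → rt; then DBU, 40 °C; 1 M HCl to pH 4
Reagents that add atoms: none
Why: The α-chloroenamine forms the acid chloride without releasing HCl (MOM groups safe), soft enolisation of the β-keto ester as its magnesium chelate gives Claisen-type C-acylation, and DBU-promoted enol lactonisation of the resulting 3,5-dioxo ester onto the remote methyl ester closes the 4-hydroxy-2-pyrone, driven by formation of the acidic pyrone.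

Step 6
Reactants: 11 methyl 6-[3-chloro-2,6-bis(methoxymethoxy)-4-methylbenzoyl]-4-hydroxy-2-oxo-2H-pyran-5-carboxylate
Product: 12 methyl 6-[3-chloro-2,6-bis(methoxymethoxy)-4-methylbenzoyl]-4-(methoxymethoxy)-2-oxo-2H-pyran-5-carboxylate
Conditions: MOMCl, i-Pr2NEt, CH2Cl2, 0 °C
Reagents that add atoms: chloromethyl methyl ether, COCCl
Why: The acidic 4-hydroxyl of the pyrone (a vinylogous carboxylic acid) is O-alkylated by the hard oxocarbenium-type electrophile, which fixes the 2-pyrone diene and matches the other acetal protecting groups.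

Step 7
Reactants: 13 ethyl 4-methylpent-3-enoate
Product: 16 triisopropyl[(5-methylhex-4-en-1-yn-1-yl)oxy]silane, via dibromoketone lithium enolate 14 (not isolated), via lithium ynolate 15 (not isolated)
Conditions: CH2Br2, LiTMP (lithium 2,2,6,6-tetramethylpiperidide, from the amine and n-BuLi), THF, −78 °C; 13; LiN(SiMe3)2; s-BuLi, −78 → 0 °C; TIPSOTf, −78 °C → rt
Reagents that add atoms: dibromomethane, BrCBr; triisopropylsilyl trifluoromethanesulfonate, CC(C)[Si](C(C)C)(C(C)C)OS(=O)(=O)C(F)(F)F
Why: In this Kowalski ester homologation LiCHBr2 adds to the ester at −78 °C (expected to outrun deprotonation of the doubly activated α-CH2), the dibromoketone enolate undergoes bromine–lithium exchange and 1,2-shift of the prenyl-CH2 group to the ynolate, and the bulky silyl triflate traps the ynolate on oxygen.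

Step 8
Reactants: 12 methyl 6-[3-chloro-2,6-bis(methoxymethoxy)-4-methylbenzoyl]-4-(methoxymethoxy)-2-oxo-2H-pyran-5-carboxylate; 16 triisopropyl[(5-methylhex-4-en-1-yn-1-yl)oxy]silane
Product: 18 methyl 2-[3-chloro-2,6-bis(methoxymethoxy)-4-methylbenzoyl]-6-(methoxymethoxy)-3-(3-methylbut-2-en-1-yl)-4-[(triisopropylsilyl)oxy]benzoate, via bridged lactone cycloadduct 17 (not isolated)
Conditions: 16 (3 equiv), PhMe, 100 °C, sealed tube
Reagents that add atoms: none
Why: The β-carbon of siloxyalkyne 16 (the carbon carrying the prenyl CH2) is the nucleophilic terminus and bonds first to pyrone C6, the δ-position of the lactone dienoate and β-position of the C5 acrylate ester, while the developing silyl-stabilised ketenium carbon is captured by the enol-ether terminus C3 in a concerted but asynchronous inverse-electron-demand [4+2] cycloaddition. This intermolecular cycloaddition closes the 2-oxabicyclo[2.2.2]octadienone 17 by forming C1–C6 and C2–C3 together, and thermal retro-[4+2] cleavage then expels CO2 and leaves ring A as a benzene without any oxidation or elimination, because the dienophile is an alkyne. The closest known reaction type is the pyrone-to-arene conversion of 2-pyrone-5-carboxylates with ynamines and alkoxyalkynes, applied here to a more highly substituted pyrone and a silyl ynol ether. No stereocentre survives, since the two bridgehead centres of racemic 17 are lost on aromatisation. The step needs regioselectivity (prenyl carbon to C6, siloxy carbon to C3), which the matched polarisation of the ynol ether and the push–pull pyrone should secure, and chemoselectivity for the diene over the aroyl carbonyl, which the two flanking MOM ethers and the absence of any Lewis acid should secure.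

Step 9
Reactants: 18 methyl 2-[3-chloro-2,6-bis(methoxymethoxy)-4-methylbenzoyl]-6-(methoxymethoxy)-3-(3-methylbut-2-en-1-yl)-4-[(triisopropylsilyl)oxy]benzoate
Product: 19 [2-{[3-chloro-2,6-bis(methoxymethoxy)-4-methylphenyl](hydroxy)methyl}-6-(methoxymethoxy)-3-(3-methylbut-2-en-1-yl)-4-[(triisopropylsilyl)oxy]phenyl]methanol (racemic)
Conditions: LiAlH4, THF, 0 °C → rt; aqueous potassium sodium tartrate work-up
Reagents that add atoms: none
Why: The small, powerful hydride should reduce both the hindered benzoate and the diaryl ketone (any phthalide formed on the way is reduced as well), giving one defined diol whose new carbinol centre is formed without control as a racemate and is removed again in step 10.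

Step 10
Reactants: 19 the racemic diol
Product: 20 2-[3-chloro-2,6-bis(methoxymethoxy)-4-methylbenzoyl]-6-(methoxymethoxy)-3-(3-methylbut-2-en-1-yl)-4-[(triisopropylsilyl)oxy]benzaldehyde
Conditions: (COCl)2, DMSO, CH2Cl2, −78 °C; Et3N, −78 → 0 °C
Reagents that add atoms: none
Why: Swern oxidation converts both hydroxyls into alkoxysulfonium ions before base is added, so aldehyde and ketone are released together and the lactol that other oxidants would carry on to a phthalide should not form.

Step 11
Reactants: 20 the protected keto aldehyde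
Product: 21 2-(3-chloro-2,6-dihydroxy-4-methylbenzoyl)-6-hydroxy-3-(3-methylbut-2-en-1-yl)-4-[(triisopropylsilyl)oxy]benzaldehyde
Conditions: HCl (ca. 1 M in MeOH), rt; then H2O
Reagents that add atoms: none
Why: Acid-catalysed acetal cleavage removes the three MOM ethers, each of which sits ortho to a carbonyl and is therefore labile, while the silyl ether retained on the C2 oxygen blocks acid-induced chroman formation between that oxygen and the prenyl alkene.

Step 12
Reactants: 21 the triphenol silyl ether
Product: 22 Pestalone E, 2-(3-chloro-2,6-dihydroxy-4-methylbenzoyl)-4,6-dihydroxy-3-(3-methylbut-2-en-1-yl)benzaldehyde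
Conditions: Bu4NF, AcOH (1:1), THF, 0 °C
Reagents that add atoms: none
Why: Fluoride attacks silicon and expels a phenoxide stabilised by the para formyl group, and the acetic acid buffer keeps the medium from becoming basic enough to trigger hydride-shift lactonisation of the o-aroylbenzaldehyde.

Compound list
1 | orcinol (5-methylbenzene-1,3-diol) | Cc1cc(O)cc(O)c1 | starting material
2 | 4-chloro-5-methylbenzene-1,3-diol | Cc1cc(O)cc(O)c1Cl | intermediate
3 | 2-chloro-1,5-bis(methoxymethoxy)-3-methylbenzene | Cc1cc(OCOC)cc(OCOC)c1Cl | intermediate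
4 | diethyl oxalate | CCOC(=O)C(=O)OCC | starting material
5 | [3-chloro-2,6-bis(methoxymethoxy)-4-methylphenyl]lithium | [Li]c1c(OCOC)cc(C)c(Cl)c1OCOC | intermediate
6 | ethyl 2-[3-chloro-2,6-bis(methoxymethoxy)-4-methylphenyl]-2-oxoacetate | CCOC(=O)C(=O)c1c(OCOC)cc(C)c(Cl)c1OCOC | intermediate
7 | 2-[3-chloro-2,6-bis(methoxymethoxy)-4-methylphenyl]-2-oxoacetic acid | OC(=O)C(=O)c1c(OCOC)cc(C)c(Cl)c1OCOC | intermediate
8 | dimethyl 3-oxoglutarate (dimethyl 3-oxopentanedioate) | COC(=O)CC(=O)CC(=O)OC | starting material
9 | 2-[3-chloro-2,6-bis(methoxymethoxy)-4-methylphenyl]-2-oxoacetyl chloride | ClC(=O)C(=O)c1c(OCOC)cc(C)c(Cl)c1OCOC | intermediate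
10 | dimethyl 2-{2-[3-chloro-2,6-bis(methoxymethoxy)-4-methylphenyl]-2-oxoacetyl}-3-oxopentanedioate | COC(=O)CC(=O)C(C(=O)OC)C(=O)C(=O)c1c(OCOC)cc(C)c(Cl)c1OCOC | intermediate
11 | methyl 6-[3-chloro-2,6-bis(methoxymethoxy)-4-methylbenzoyl]-4-hydroxy-2-oxo-2H-pyran-5-carboxylate | COC(=O)C1=C(C(=O)c2c(OCOC)cc(C)c(Cl)c2OCOC)OC(=O)C=C1O | intermediate
12 | methyl 6-[3-chloro-2,6-bis(methoxymethoxy)-4-methylbenzoyl]-4-(methoxymethoxy)-2-oxo-2H-pyran-5-carboxylate | COC(=O)C1=C(C(=O)c2c(OCOC)cc(C)c(Cl)c2OCOC)OC(=O)C=C1OCOC | intermediate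
13 | ethyl 4-methylpent-3-enoate | CCOC(=O)CC=C(C)C | starting material
14 | lithium enolate of 1,1-dibromo-5-methylhex-4-en-2-one | [Li+].[O-]C(CC=C(C)C)=C(Br)Br | intermediate
15 | lithium 5-methylhex-4-en-1-yn-1-olate | [Li+].[O-]C#CCC=C(C)C | intermediate
16 | triisopropyl[(5-methylhex-4-en-1-yn-1-yl)oxy]silane | CC(C)=CCC#CO[Si](C(C)C)(C(C)C)C(C)C | intermediate
17 | methyl 1-[3-chloro-2,6-bis(methoxymethoxy)-4-methylbenzoyl]-5-(methoxymethoxy)-7-(3-methylbut-2-en-1-yl)-3-oxo-8-[(triisopropylsilyl)oxy]-2-oxabicyclo[2.2.2]octa-5,7-diene-6-carboxylate (racemic, no configuration assigned) | C12(C(=O)c3c(OCOC)cc(C)c(Cl)c3OCOC)OC(=O)C(C(OCOC)=C1C(=O)OC)C(O[Si](C(C)C)(C(C)C)C(C)C)=C2CC=C(C)C | intermediate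
18 | methyl 2-[3-chloro-2,6-bis(methoxymethoxy)-4-methylbenzoyl]-6-(methoxymethoxy)-3-(3-methylbut-2-en-1-yl)-4-[(triisopropylsilyl)oxy]benzoate | CC(C)=CCc1c(O[Si](C(C)C)(C(C)C)C(C)C)cc(OCOC)c(C(=O)OC)c1C(=O)c1c(OCOC)cc(C)c(Cl)c1OCOC | intermediate
19 | [2-{[3-chloro-2,6-bis(methoxymethoxy)-4-methylphenyl](hydroxy)methyl}-6-(methoxymethoxy)-3-(3-methylbut-2-en-1-yl)-4-[(triisopropylsilyl)oxy]phenyl]methanol (racemic) | CC(C)=CCc1c(O[Si](C(C)C)(C(C)C)C(C)C)cc(OCOC)c(CO)c1C(O)c1c(OCOC)cc(C)c(Cl)c1OCOC | intermediate
20 | 2-[3-chloro-2,6-bis(methoxymethoxy)-4-methylbenzoyl]-6-(methoxymethoxy)-3-(3-methylbut-2-en-1-yl)-4-[(triisopropylsilyl)oxy]benzaldehyde | CC(C)=CCc1c(O[Si](C(C)C)(C(C)C)C(C)C)cc(OCOC)c(C=O)c1C(=O)c1c(OCOC)cc(C)c(Cl)c1OCOC | intermediate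
21 | 2-(3-chloro-2,6-dihydroxy-4-methylbenzoyl)-6-hydroxy-3-(3-methylbut-2-en-1-yl)-4-[(triisopropylsilyl)oxy]benzaldehyde | CC(C)=CCc1c(O[Si](C(C)C)(C(C)C)C(C)C)cc(O)c(C=O)c1C(=O)c1c(O)cc(C)c(Cl)c1O | intermediate
22 | Pestalone E, 2-(3-chloro-2,6-dihydroxy-4-methylbenzoyl)-4,6-dihydroxy-3-(3-methylbut-2-en-1-yl)benzaldehyde | CC(C)=CCc1c(O)cc(O)c(C=O)c1C(=O)c1c(O)cc(C)c(Cl)c1O | target

Total step count: 12. Longest linear sequence: 11 steps (steps 1–6 and 8–12, from orcinol); the alkyne branch is the single step 7.

Steps most likely to fail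

Step 8 (key cycloaddition). The siloxyalkyne may be consumed by silyl migration to a silylketene or by oligomerisation before it adds to the crowded C6 of the pyrone, or it may add across the aroyl carbonyl. The fallback sets out from pyrone 12 and replaces the alkyne by an alkene dienophile of the same polarity that aromatises by elimination. Johnson–Claisen rearrangement of 2-methylbut-3-en-2-ol with trimethyl orthoacetate (cat. EtCO2H, 120 °C) should give methyl 5-methylhex-4-enoate F1. LiN(i-Pr)2 and then TIPSOTf (THF, −78 °C) should convert it into the ketene silyl acetal 1-methoxy-5-methyl-1-(triisopropylsiloxy)hexa-1,4-diene F2. Heating F2 with 12 in toluene should give the bridged lactone cycloadduct F3, which loses CO2 to the cyclohexadiene F4. Elimination of methanol from F4 (on heating or with Et3N) aromatises ring A, and the route is rejoined at 18. The conversion of 2-pyrones into arenes with ketene acetals, with loss of CO2 and an alcohol, is established chemistry with the same regiochemical bias.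

Step 5 (pyrone assembly). The α-keto acid chloride may lose CO, or the MOM ethers may be cleaved during activation. The unpurified tricarbonyl may also be O-acylated, or may close through the aryl ketone instead of lactonising. The fallback sets out from acid 7 and uses an isolated neutral acyl donor in a stepwise sequence. Activation with 1,1'-carbonyldiimidazole (THF, rt) should give the acyl imidazolide F5, which acylates the preformed magnesium enolate of 8 (MgCl2, Et3N, MeCN) on carbon. Tricarbonyl 10 is then isolated and lactonised in a separate operation (DBU, PhMe, 60 °C), so the route is rejoined at 10 and continues to 11.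

Step 10 (double oxidation). The aldehyde may be released while the carbinol is still free, so that a lactol forms and is oxidised on to the phthalide. Alternatively, the activated, electron-rich diaryl carbinol may ionise and close to a cyclic ether. The fallback sets out from diol 19 and handles the two hydroxyls one at a time. Selective silylation of the primary hydroxyl (Et3SiCl, imidazole, CH2Cl2, −20 °C) should give the triethylsilyl ether F6. Dess–Martin oxidation (NaHCO3, CH2Cl2) of the remaining diaryl carbinol gives the ketone F7, and AcOH/THF/H2O removes the triethylsilyl group to the hydroxy ketone F8. A second Dess–Martin oxidation gives 20, where the route is rejoined. With the ketone installed first, the hemiketal of F8 cannot be oxidised to a lactone.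

Further compounds
F1 | step 8 | methyl 5-methylhex-4-enoate | COC(=O)CCC=C(C)C
F2 | step 8 | 1-methoxy-5-methyl-1-(triisopropylsiloxy)hexa-1,4-diene (ketene acetal geometry not controlled and inconsequential) | COC(O[Si](C(C)C)(C(C)C)C(C)C)=CCC=C(C)C
F3 | step 8 | methyl 1-[3-chloro-2,6-bis(methoxymethoxy)-4-methylbenzoyl]-8-methoxy-5-(methoxymethoxy)-7-(3-methylbut-2-en-1-yl)-3-oxo-8-[(triisopropylsilyl)oxy]-2-oxabicyclo[2.2.2]oct-5-ene-6-carboxylate (racemic diastereomer mixture, no configuration assigned) | C12(C(=O)c3c(OCOC)cc(C)c(Cl)c3OCOC)OC(=O)C(C(OCOC)=C1C(=O)OC)C(OC)(O[Si](C(C)C)(C(C)C)C(C)C)C2CC=C(C)C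
F4 | step 8 | methyl 2-[3-chloro-2,6-bis(methoxymethoxy)-4-methylbenzoyl]-4-methoxy-6-(methoxymethoxy)-3-(3-methylbut-2-en-1-yl)-4-[(triisopropylsilyl)oxy]cyclohexa-1,5-diene-1-carboxylate (racemic diastereomer mixture, no configuration assigned) | CC(C)=CCC1C(OC)(O[Si](C(C)C)(C(C)C)C(C)C)C=C(OCOC)C(C(=O)OC)=C1C(=O)c1c(OCOC)cc(C)c(Cl)c1OCOC
F5 | step 5 | 1-[3-chloro-2,6-bis(methoxymethoxy)-4-methylphenyl]-2-(1H-imidazol-1-yl)ethane-1,2-dione | O=C(C(=O)c1c(OCOC)cc(C)c(Cl)c1OCOC)n1ccnc1
F6 | step 10 | [3-chloro-2,6-bis(methoxymethoxy)-4-methylphenyl]{3-(methoxymethoxy)-6-(3-methylbut-2-en-1-yl)-2-{[(triethylsilyl)oxy]methyl}-5-[(triisopropylsilyl)oxy]phenyl}methanol (racemic) | CC(C)=CCc1c(O[Si](C(C)C)(C(C)C)C(C)C)cc(OCOC)c(CO[Si](CC)(CC)CC)c1C(O)c1c(OCOC)cc(C)c(Cl)c1OCOC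
F7 | step 10 | [3-chloro-2,6-bis(methoxymethoxy)-4-methylphenyl]{3-(methoxymethoxy)-6-(3-methylbut-2-en-1-yl)-2-{[(triethylsilyl)oxy]methyl}-5-[(triisopropylsilyl)oxy]phenyl}methanone | CC(C)=CCc1c(O[Si](C(C)C)(C(C)C)C(C)C)cc(OCOC)c(CO[Si](CC)(CC)CC)c1C(=O)c1c(OCOC)cc(C)c(Cl)c1OCOC
F8 | step 10 | [3-chloro-2,6-bis(methoxymethoxy)-4-methylphenyl]{2-(hydroxymethyl)-3-(methoxymethoxy)-6-(3-methylbut-2-en-1-yl)-5-[(triisopropylsilyl)oxy]phenyl}methanone | CC(C)=CCc1c(O[Si](C(C)C)(C(C)C)C(C)C)cc(OCOC)c(CO)c1C(=O)c1c(OCOC)cc(C)c(Cl)c1OCOC
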